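Divide the incoming ligand charged by twice the starting complex charged, and call that ratio the cap; each complex takes two ligands.

| setting | north-east | south | south-west | dawn | noon | dusk | summer |
|---|---|---|---|---|---|---|---|
| starting complex | 20 mM | 10 mM | 40 mM | 20 mM | 20 mM | 20 mM (fed, over 50 min) | 20 mM |
| incoming ligand | 30 mM | 30 mM | 30 mM | 30.0 mM (fed, over 50 min) | 30.0 mM | 30.0 mM | 30.0 mM (in portions, 2, over 50 min) |
| remark | run made earlier | run made earlier | run made earlier | all else is in the flask from the start; the feed brings no volume worth counting | everything together at the start | all else is in the flask from the start; the feed brings no volume worth counting | first portion at the start, last at 50 min |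
| time |  |  |  | 1.0 h | 1.0 h | 1.0 h | 1.0 h |

- the flask that comes out highest in amount of complex with two exchanged, in percent of the starting complex charged, or "all alike" when all lie within 1.5 percentage points (dawn / noon / dusk / summer / all alike)
- complex with two exchanged at the end, in percent of the starting complex charged, dawn
- complex with two exchanged at the end, in percent of the starting complex charged, noon
- complex with two exchanged at the end, in percent of the starting complex charged, dusk
- complex with two exchanged at the end, in percent of the starting complex charged, summer

- what was read earlier has a scatter of 2 percentage points, one standard deviation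

| run | time / min | complex with two exchanged / % | complex with one exchanged / % |
|---|---|---|---|
| north-east | 3.00 | 9 | 5 |
| north-east | 10.0 | 39 | 9 |
| north-east | 15.0 | 40 | 5 |
| north-east | 25.0 | 56 | 3 |
| north-east | 40.0 | 61 | 5 |
| north-east | 50.0 | 64 | 4 |
| north-east | 60.0 | 65 | 4 |
| south | 10.0 | 33 | 8 |
| south | 20.0 | 57 | 6 |
| south | 30.0 | 72 | 3 |
| south | 40.0 | 81 | 6 |
| south | 50.0 | 83 | 2 |
| south | 60.0 | 89 | 2 |
| south | 80.0 | 92 | 3 |
| south-west | 4.00 | 11 | 9 |
| south-west | 12.0 | 27 | 11 |
| south-west | 20.0 | 36 | 9 |
| south-west | 30.0 | 33 | 9 |
| south-west | 40.0 | 31 | 5 |
| south-west | 60.0 | 34 | 5 |
| south-west | 80.0 | 32 | 3 |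

(standard deviation of a reading: 2 percentage points)

Read the last rows against the cap. The north-east run has a cap of 0.750 and ends with 69.0% of its complex exchanged at least once. South has 1.50 and reaches 95.0%, while south-west has 0.375 and stops at 35.0%. Incoming ligand is the limiting reagent in north-east and in south-west, where the cap stands below one.

The highest one-exchanged reading in south-west is 11%, so I let that form pass straight through. Let f be the untouched fraction of complex and s the ligand left, as a fraction of twice the complex charged. I take one rate for both, f·s/θ. Then s−f stays constant, and s/f changes by the factor exp((s−f)t/θ).

The last north-east row gives f = 31.0%, and from it the ligand clock θ, the time that divides f·s in that rate at this complex charge: 11.1 min, a reading with its scatter. South, with half the complex, gives 21.6 min from its row at 30.0 min, twice the north-east clock, also a reading.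

Noon repeats north-east, so I read 65%. A steady feed arrives on average 25.0 min late, and f and s enter the rate alike, so for dawn and dusk I run that curve for 35.0 min. This gives f = 37.9%; taking off the 5% of one-exchanged complex read in north-east at 40.0 min leaves 57.1%. In summer the first portion runs at half the cap for 50 min and leaves f = 63.9%. The last 10.0 min bring f to 48.6%, which leaves 46.4%. So I put noon highest.

The forecast differs at the top: it names dawn, where the feed “stays below capacity until late”, with 68% for dawn, 65% for noon, 58% for dusk and 51% for summer.

The flasks give 56.5% for dawn, 67.4% for noon, 56.8% for dusk and 49.0% for summer, so noon is highest.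

    starting complex + incoming ligand → leaving ligand + complex with one exchanged (k = 0.100 /M/s)
    complex with one exchanged + incoming ligand → leaving ligand + complex with two exchanged (k = 0.830 /M/s)
    incoming ligand ⇌ dormant form (K = 1.50, k = 0.0510 /s)

With θ at 11.1 min, summer's reckoned f of 48.6% stands against 45% in the flask. Now take summer with 75 mM of incoming ligand, which raises the cap to 1.88. In that flask I reckon that the first portion leaves f = 21.3%, and the same clock over the last 10.0 min gives 8.54%. That neighbouring flask ends with 7.2% of its starting complex untouched and 91.8% as complex with two exchanged.

The earlier runs and the new flask stem from a simulated flask from invented constants; noise was put on by code.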